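## The problem

Compound 13 is a hexasubstituted benzene: C1 carries the CH2 group bound to the nitrogen of a pyrrolidin-2-one ring, C2, C5 and C6 carry bromine, and C3 and C4 carry the two hydroxyls of a catechol. The arene and the lactam are joined only through the exocyclic C1–CH2–N bond, so the task is to place six substituents on one ring without positional ambiguity. Electrophilic substitution of a simple benzyl lactam could not by itself tell C2 from C6 or deliver the oxygens to C3 and C4. There is no stereocentre in 13; the single sp3 ring centre met on the way (the future C1) is racemic and is erased on aromatisation, so no stereochemical relay has to be planned. The fragile features are three: the free catechol, which halogens, quinone oxidants or air in base turn into an o-quinone; the C1–CH2–N bond, which lies para to the C4 hydroxyl and is open to ipso attack; and the aryl bromides, which would not survive reducing or strongly basic steps and therefore belong at the very end. The lactam is sturdy but has an acidic α-CH2 and can open in hot hydroxide. The enabling feature is that C3 and C4 have the oxidation pattern of an oxalyl unit and their neighbours C2 and C5 can each carry a carboxyl group, so that C2–C1–C6–C5 is the α,β,β′,α′ chain of an adipate substituted at its 3-position. Each carboxyl then sits ortho to a hydroxyl, where bromine can later replace it.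

## Retrosynthesis

**13 back to 12.** The three C–Br bonds are cut last. C6–Br goes back to C6–H, and C2–Br and C5–Br go back to C–CO2H, giving the dihydroxyterephthalic acid 12. The carboxyls are there anyway as the activating groups of the ring synthesis, so removing them and brominating in one operation saves a separate decarboxylation. The forward reaction must substitute at one C–H para to a hydroxyl and ipso at two carboxyl-bearing carbons ortho to a hydroxyl, without lasting oxidation of the catechol and without ipso attack at C1.

**12 back to 10.** Ester hydrolysis relates 12 to the diethyl ester 11, and adding two hydrogens across C1–C6 relates 11 to the 5,6-dihydrocatechol 10 (a cyclohexa-1,3-diene-2,3-diol diester). This takes the problem out of aromatic chemistry: 10 is the bis-enol of a cyclic 1,2-dione flanked by two esters and can be made by carbonyl condensation. The forward step must remove one hydrogen from each of the two sp3 ring carbons and stop at the catechol.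

**10 back to 7 and 8 (key disconnection).** The ring bonds C2–C3 and C4–C5 are cut, releasing C3/C4 as diethyl oxalate 8 and the remaining four ring carbons plus both esters as the 3-substituted adipate 7. Cutting on both sides of the symmetrical oxalyl unit means there is only one way to join the pieces, so the oxygens, the esters and the side chain are fixed by connectivity alone. Cutting elsewhere in the ring (for instance C1–C2 or C5–C6) would leave two unsymmetrical partners and a regiochemical question. Compound 7 is an open-chain diester with one racemic centre. The forward reaction must acylate both ester α-carbons with one oxalate molecule, by way of the mono-acylated triester 9, in preference to the lactam α-carbon and to self-condensation of the adipate.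

**7 back to 4.** Esterification relates 7 to the diacid 6, and the two carboxyl carbons of 6 are reconnected as the alkene of the cyclohexene 4. A 4-substituted cyclohexene gives a 3-substituted adipic acid on oxidative cleavage, so the 1,3-relationship between the side chain and the nearer carboxyl comes from the ring and needs no C–C bond formation. The forward step needs an oxidative cleavage that cuts the alkene to two acids by way of the ozonide 5 but leaves the N-alkyl lactam alone.

**4 back to 1 and 2.** The exocyclic CH2–N bond and the lactam N–C(=O) bond are cut, giving cyclohex-3-ene-1-carbaldehyde 1 (a commercial Diels–Alder adduct) and ethyl 4-aminobutanoate hydrochloride 2 (commercial). Reductive amination to the amino ester 3 followed by lactamisation builds the N-substituted pyrrolidinone in one flask. Attaching a preformed lactam ring by N-alkylation would first require the aldehyde to be reduced and activated.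

## Roads not taken

Alternative 1: The ring bonds C1–C2 and C5–C6 are cut. In the forward sense 2,5-dibromo-3,4-dimethoxythiophene 1,1-dioxide A1 would add across the triple bond of 1-(3-bromoprop-2-yn-1-yl)pyrrolidin-2-one A2. The bridged adduct would aromatise by cheletropic extrusion of its sulfonyl bridge to give 1-[(2,3,6-tribromo-4,5-dimethoxyphenyl)methyl]pyrrolidin-2-one A3, and O-demethylation of A3 would give 13.
- Merits: the cycloaddition places all six substituents, bromines included, in one convergent step. The diene A1 is symmetrical, so there is no regiochemical issue, and no bromination of a free catechol is needed. The route could be about five steps, which is shorter than the chosen plan.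
- Weak points: A1 must be made by S-oxidation of an electron-rich brominated thiophene, where ring oxidation competes. Thiophene dioxides react best as electron-poor dienes with electron-rich or strained partners. The two methoxy groups of A1 blunt that character, and A2 is neither electron-rich nor strained and is thermally delicate as a haloalkyne. The temperatures an alkyne partner usually demands invite dimerisation of A1 and decomposition of A2 before A3 can form.
- Comparison: Alternative 1 is better in step count and convergence. The chosen plan sets against this a ring-forming step of an established type with commodity reagents, and pays for it with three steps after the ring is built.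

Alternative 2: The ring bonds C4–C5 and C1–C2 are cut. TiCl4 would join 1,4-dimethoxy-1,3-bis(trimethylsilyloxy)buta-1,3-diene A4 with (E)-4-methoxy-1-(2-oxopyrrolidin-1-yl)but-3-en-2-one A5. The methoxy-bearing terminus of A4 adds to the β-carbon of A5 and the central carbon condenses with the ketone, giving methyl 2-hydroxy-3-methoxy-6-[(2-oxopyrrolidin-1-yl)methyl]benzoate A6. From A6, ester hydrolysis, O-demethylation and bromination (one ipso-bromodecarboxylation at C2, two C–H brominations at C5 and C6) would follow.
- Merits: the arene A6 is formed directly at the right oxidation level, so no dehydrogenation is needed. Only one carboxyl has to be replaced, and both oxygens are in place.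
- Weak points: two modes of union are possible, and the regiochemistry rests on terminal-carbon-first conjugate addition. A5 is an α-amido ketone whose carbonyls, together with the lactam, bind TiCl4 and can erode yield and selectivity. Both A4 and A5 are moisture-sensitive and each needs a short synthesis of its own. An extra ether cleavage is needed after A6.
- Comparison: the step count is about the same, and Alternative 2 is better in reaching the aromatic level directly. The chosen plan sets against it a symmetrical two-carbon partner that allows only one mode of ring closure, and the absence of a strong Lewis acid next to the lactam.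

Alternative 3: The C3–O and C4–O bonds are cut. 1,2,3,4,5-Pentabromo-6-(bromomethyl)benzene A7 would alkylate pyrrolidin-2-one A8 on nitrogen to give 1-[(2,3,4,5,6-pentabromophenyl)methyl]pyrrolidin-2-one A9. Ethane-1,2-diol A10 with Cs2CO3 in hot dimethyl sulfoxide would then displace two neighbouring ring bromides of A9 to give 1-[(5,7,8-tribromo-2,3-dihydro-1,4-benzodioxin-6-yl)methyl]pyrrolidin-2-one A11, and the two-carbon bridge of A11 would be cleaved to reach 13.
- Merits: this is the shortest route, about three steps. A7, A8 and A10 are simple reagents, and the benzylic carbon and all three final bromines are present from the start.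
- Weak points: the five C–Br positions of A9 differ only in their relation to a weakly perturbing CH2N group. Nothing directs the first substitution to C3 or C4 rather than C2, so ring fusion across C2–C3 is equally plausible. The arene of A9 has no activating group for nucleophilic substitution, and hot basic dimethyl sulfoxide invites reduction or migration of bromine. The ethylene bridge of A11 is one of the hardest catechol ethers to cleave.
- Comparison: Alternative 3 is far better in step count. The chosen plan sets against this that every substituent position follows from skeletal connectivity and not from a selectivity the substrate does not obviously provide, and that no stubborn bridge has to be removed.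

Key step: step 4

Assumption: 13 is achiral, so every chiral intermediate (1, 3, 4, 5, 6, 7, 9 and 10) is carried as a racemate or diastereomer mixture; 2 is used as its commercial hydrochloride.

## Route

Step 1
Reactants: 1 cyclohex-3-ene-1-carbaldehyde (racemic); 2 ethyl 4-aminobutanoate hydrochloride
Product: 4 1-[(cyclohex-3-en-1-yl)methyl]pyrrolidin-2-one (racemic), via amino ester 3 (not isolated)
Conditions: 2 (1.2 equiv), Et3N (1.2 equiv), NaBH(OAc)3 (1.5 equiv), ClCH2CH2Cl, rt; then 80 °C
Reagents that add atoms: none
Why: Direct reductive amination of an aliphatic aldehyde with a primary amine; NaBH(OAc)3 reduces the iminium ion but not the aldehyde, ester or alkene, and the secondary γ-amino ester 3 closes to the five-membered lactam on heating with loss of ethanol. The slight excess of 2 suppresses double alkylation, and the stereocentre of 1 is untouched and stays racemic.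

Step 2
Reactants: 4 1-[(cyclohex-3-en-1-yl)methyl]pyrrolidin-2-one
Product: 6 3-[(2-oxopyrrolidin-1-yl)methyl]hexanedioic acid (racemic), via ozonide 5 (not isolated)
Conditions: O3, CH2Cl2, −78 °C; N2 purge; then HCO2H, 30% aq H2O2, warm to 70 °C (CH2Cl2 distilled off)
Reagents that add atoms: ozone, O=[O+][O-]; hydrogen peroxide, OO
Why: Ozonolysis (Criegee mechanism) of the only C=C bond gives ozonide 5, and performic acid formed in the flask oxidises both termini to carboxylic acids; cutting the ring alkene leaves the side-chain carbon as C3 of a hexanedioic acid. The tertiary lactam is inert to ozone at −78 °C and to the peracid.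

Step 3
Reactants: 6 3-[(2-oxopyrrolidin-1-yl)methyl]hexanedioic acid
Product: 7 diethyl 3-[(2-oxopyrrolidin-1-yl)methyl]hexanedioate (racemic)
Conditions: EtOH, H2SO4 (cat.), reflux
Reagents that add atoms: ethanol, CCO
Why: Fischer esterification driven by excess ethanol; the five-membered lactam is stable in acidic ethanol, and any ring-opened amino ester would re-close to the lactam once neutralised and warmed, as in step 1.

Step 4
Reactants: 7 diethyl 3-[(2-oxopyrrolidin-1-yl)methyl]hexanedioate; 8 diethyl oxalate
Product: 10 diethyl 2,3-dihydroxy-5-[(2-oxopyrrolidin-1-yl)methyl]cyclohexa-1,3-diene-1,4-dicarboxylate (racemic; bis-enol of the 2,3-dione), via open-chain oxalyl triester 9 (not isolated)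
Conditions: NaOEt (2.2 equiv), 8 (1.1 equiv), EtOH–toluene, 0 → 80 °C, EtOH distilled off; then cold 1 M HCl
Reagents that add atoms: none
Why: Ethoxide reversibly forms the ester enolates of 7; the enolate at the less hindered adipate C5 adds to one carbonyl of the non-enolisable, strongly electrophilic oxalate 8 and expels ethoxide (crossed Claisen condensation) to give 9, held as its stabilised enolate. The enolate at adipate C2 then attacks the remaining oxalyl ester carbonyl in a 6-exo-trig Dieckmann-type closure, forming the second C–C bond and the carbocycle; whichever α-carbon reacts first, the same ring results. The closest known reaction is the condensation of diethyl adipate itself with diethyl oxalate to diethyl 2,3-dioxocyclohexane-1,4-dicarboxylate. Every step is reversible, and the sequence is pulled forward by double deprotonation of the cyclic bis(β-keto ester), which is why more than two equivalents of base are used and ethanol is removed. The step needs selectivity for the two ester α-carbons over the lactam α-carbon and over five-ring Dieckmann closure of 7. The lactam α-hydrogens are markedly less acidic than ester α-hydrogens, so ethoxide generates essentially only ester enolates, and the oxalate is a far better acceptor than an unactivated ester while self-condensation of 7 remains reversible. No stereocentre is created: the existing one stays racemic and the two new α-centres are erased by enolisation. Cold acid releases 10 as the hydrogen-bonded bis-enol.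

Step 5
Reactants: 10 diethyl 2,3-dihydroxy-5-[(2-oxopyrrolidin-1-yl)methyl]cyclohexa-1,3-diene-1,4-dicarboxylate
Product: 11 diethyl 2,3-dihydroxy-5-[(2-oxopyrrolidin-1-yl)methyl]benzene-1,4-dicarboxylate
Conditions: DDQ (1.05 equiv), 1,4-dioxane, rt → 60 °C
Reagents that add atoms: none
Why: DDQ dehydrogenation; 10 is a cyclohexa-1,3-diene, so hydride abstraction from an allylic hydrogen on one of the two sp3 ring carbons gives a hydroxy-stabilised arenium ion that loses a proton to the arene. Aromatisation removes the only stereocentre, and with one equivalent of oxidant the electron-poor, doubly hydrogen-bonded catechol diester should resist further oxidation.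

Step 6
Reactants: 11 diethyl 2,3-dihydroxy-5-[(2-oxopyrrolidin-1-yl)methyl]benzene-1,4-dicarboxylate
Product: 12 2,3-dihydroxy-5-[(2-oxopyrrolidin-1-yl)methyl]benzene-1,4-dicarboxylic acid
Conditions: 2 M aq NaOH (6 equiv), EtOH, 70 °C, Ar; then HCl to pH 1, 0 °C
Reagents that add atoms: sodium hydroxide, [Na+].[OH-]
Why: Acyl–oxygen saponification of both salicylate-type esters; warm excess hydroxide is needed because the neighbouring phenoxides deactivate the esters, and argon protects the catecholate from air. The tertiary five-membered lactam is attacked by hydroxide far more slowly than the esters and should survive at 70 °C, and acidification precipitates the diacid 12.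

Step 7
Reactants: 12 2,3-dihydroxy-5-[(2-oxopyrrolidin-1-yl)methyl]benzene-1,4-dicarboxylic acid
Product: 13 1-[(2,3,6-tribromo-4,5-dihydroxyphenyl)methyl]pyrrolidin-2-one
Conditions: Br2 (3.2 equiv), AcOH–H2O (3:1), rt → 45 °C; then aq Na2S2O4 wash
Reagents that add atoms: bromine, BrBr
Why: Electrophilic aromatic bromination; the one ring C–H is para to the C3 hydroxyl, and each carboxyl-bearing carbon is ortho to a hydroxyl, so bromine adds ipso and the carboxyl leaves as CO2 (ipso-bromodecarboxylation, as when bromine water converts salicylic or 4-hydroxybenzoic acid to tribromophenol). The aqueous medium keeps the carboxyl groups ionisable so that CO2 is lost from each ipso adduct, and the Na2S2O4 wash destroys excess bromine and returns any o-quinone to the catechol.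

## Compound list

1 | cyclohex-3-ene-1-carbaldehyde (racemic) | O=CC1CCC=CC1 | starting material
2 | ethyl 4-aminobutanoate hydrochloride | CCOC(=O)CCCN.Cl | starting material
3 | ethyl 4-{[(cyclohex-3-en-1-yl)methyl]amino}butanoate (racemic) | CCOC(=O)CCCNCC1CCC=CC1 | intermediate
4 | 1-[(cyclohex-3-en-1-yl)methyl]pyrrolidin-2-one (racemic) | O=C1CCCN1CC1CCC=CC1 | intermediate
5 | 1-[(7,8,9-trioxabicyclo[4.2.1]nonan-3-yl)methyl]pyrrolidin-2-one (ozonide, mixture of diastereomers) | O=C1CCCN1CC1CCC2OOC(C1)O2 | intermediate
6 | 3-[(2-oxopyrrolidin-1-yl)methyl]hexanedioic acid (racemic) | O=C(O)CCC(CN1CCCC1=O)CC(=O)O | intermediate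
7 | diethyl 3-[(2-oxopyrrolidin-1-yl)methyl]hexanedioate (racemic) | CCOC(=O)CCC(CN1CCCC1=O)CC(=O)OCC | intermediate
8 | diethyl oxalate | CCOC(=O)C(=O)OCC | starting material
9 | diethyl 2-(2-ethoxy-2-oxoacetyl)-4-[(2-oxopyrrolidin-1-yl)methyl]hexanedioate (mixture of diastereomers, drawn as the keto form) | CCOC(=O)C(=O)C(CC(CN1CCCC1=O)CC(=O)OCC)C(=O)OCC | intermediate
10 | diethyl 2,3-dihydroxy-5-[(2-oxopyrrolidin-1-yl)methyl]cyclohexa-1,3-diene-1,4-dicarboxylate (racemic) | CCOC(=O)C1=C(O)C(O)=C(C(=O)OCC)C(CN2CCCC2=O)C1 | intermediate
11 | diethyl 2,3-dihydroxy-5-[(2-oxopyrrolidin-1-yl)methyl]benzene-1,4-dicarboxylate | CCOC(=O)c1cc(CN2CCCC2=O)c(C(=O)OCC)c(O)c1O | intermediate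
12 | 2,3-dihydroxy-5-[(2-oxopyrrolidin-1-yl)methyl]benzene-1,4-dicarboxylic acid | O=C(O)c1cc(CN2CCCC2=O)c(C(=O)O)c(O)c1O | intermediate
13 | 1-[(2,3,6-tribromo-4,5-dihydroxyphenyl)methyl]pyrrolidin-2-one | O=C1CCCN1Cc1c(Br)c(O)c(O)c(Br)c1Br | target

## Step count and least certain steps

Total step count: 7. Longest linear sequence: 7 steps (1 to 13).

**Step 4 (key step).** The sequence may stall after the first acylation, because the ring-closing acylation takes place at the α-carbon next to the branched carbon and every stage is reversible. Five-ring self-condensation of 7 may also draw material off before the oxalate captures the enolate. The fallback separates the two bond formations and changes the way the second enolate is made. It sets out from 7 and 8. NaOEt (1 equiv) with a large excess of 8 in Et2O at 0 °C to rt should acylate the less hindered α-carbon and stop at the sodium enolate of 9, which is acidified and isolated. The ring is then closed by Lewis-acid soft enolisation with TiCl4 (3 equiv) and Et3N (4 equiv) in CH2Cl2 at −10 °C to rt. Tetravalent titanium chelates the 1,2-dicarbonyl of the ethoxalyl group and activates its ester, while the amine generates the titanium enolate of the remaining ester for an irreversible Dieckmann-type closure. The fallback returns to the route at 10 and makes no compound outside the list; its entry below is F0.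

**Step 7.** Bromine in water may oxidise the catechol faster than it substitutes, may attack ipso at C1 (para to the C4 hydroxyl) with loss of the side chain, or may leave the more hindered C2 carboxyl unreplaced. The fallback decouples decarboxylation from bromination and sets out from 12. Protodecarboxylation with Cu2O (cat.) and 1,10-phenanthroline in quinoline–N-methylpyrrolidinone at 170 °C should give 1-[(3,4-dihydroxyphenyl)methyl]pyrrolidin-2-one F1. The three free ring positions of F1 are each ortho or para to a hydroxyl and are then brominated exhaustively with Br2 (3.1 equiv) in anhydrous AcOH at rt, the non-oxidising conditions under which catechols are perbrominated. This returns to the route at 13.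

**Step 5.** DDQ may go on to oxidise the product catechol to an o-quinone or abstract hydride from the benzylic CH2 para to the C4 hydroxyl. The fallback replaces the stoichiometric quinone by acceptorless catalytic dehydrogenation. It sets out from 10, which is heated with 10% Pd/C (zerovalent palladium on carbon) in refluxing p-cymene under a nitrogen stream, so that hydrogen is swept out and no oxidant able to touch the catechol is present. It returns at 11 and makes no compound outside the list; its entry below is F0.

**Step 6.** Hydrolysis of the ester flanked by the hydroxyl and the CH2N group may be slow, and pushing the hydroxide conditions may then open the lactam or allow air oxidation of the catecholate. The fallback changes from acyl–oxygen to alkyl–oxygen cleavage. It sets out from 11, which is treated with BBr3 (excess) in CH2Cl2 at −10 °C to rt; boron chelates each hydroxy ester and bromide removes the ethyl groups as bromoethane, with no hydroxide present. Aqueous work-up returns to the route at 12, and no compound outside the list is made; its entry below is F0.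

## Further compounds

F0 | step 4 | none | none
F1 | step 7 | 1-[(3,4-dihydroxyphenyl)methyl]pyrrolidin-2-one | O=C1CCCN1Cc1ccc(O)c(O)c1
F0 | step 5 | none | none
F0 | step 6 | none | none
A1 | alternative 1 | 2,5-dibromo-3,4-dimethoxythiophene 1,1-dioxide | COC1=C(Br)S(=O)(=O)C(Br)=C1OC
A2 | alternative 1 | 1-(3-bromoprop-2-yn-1-yl)pyrrolidin-2-one | O=C1CCCN1CC#CBr
A3 | alternative 1 | 1-[(2,3,6-tribromo-4,5-dimethoxyphenyl)methyl]pyrrolidin-2-one | O=C1CCCN1Cc1c(Br)c(OC)c(OC)c(Br)c1Br
A4 | alternative 2 | 1,4-dimethoxy-1,3-bis(trimethylsilyloxy)buta-1,3-diene | COC=C(O[Si](C)(C)C)C=C(OC)O[Si](C)(C)C
A5 | alternative 2 | (E)-4-methoxy-1-(2-oxopyrrolidin-1-yl)but-3-en-2-one | CO/C=C/C(=O)CN1CCCC1=O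
A6 | alternative 2 | methyl 2-hydroxy-3-methoxy-6-[(2-oxopyrrolidin-1-yl)methyl]benzoate | COC(=O)c1c(O)c(OC)ccc1CN1CCCC1=O
A7 | alternative 3 | 1,2,3,4,5-pentabromo-6-(bromomethyl)benzene | BrCc1c(Br)c(Br)c(Br)c(Br)c1Br
A8 | alternative 3 | pyrrolidin-2-one | O=C1CCCN1
A9 | alternative 3 | 1-[(2,3,4,5,6-pentabromophenyl)methyl]pyrrolidin-2-one | O=C1CCCN1Cc1c(Br)c(Br)c(Br)c(Br)c1Br
A10 | alternative 3 | ethane-1,2-diol | OCCO
A11 | alternative 3 | 1-[(5,7,8-tribromo-2,3-dihydro-1,4-benzodioxin-6-yl)methyl]pyrrolidin-2-one | O=C1CCCN1Cc1c(Br)c2OCCOc2c(Br)c1Br
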